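**Plan**

- Numbering: ring carbons C1–C16 follow the target SMILES (C1 bears =CH2; C2, C7, C16 OAc; C15 OH; C5, C9, C14 Me). The enabling feature is the cyclohexene C8–C9–C10–C14–C15–C16, oxygenated at C15/C16 and cis-fused through C10–C14 (C14 quaternary) to the cyclopentane C10–C11–C12–C13–C14: the [4+2] retron of a 2-methylcyclopent-2-enone and a 1,3-dioxygenated penta-1,3-diene.
- Cuts: C1–C2 (ring-closing Nozaki–Hiyama–Kishi), C7–C8 (intermolecular NHK), C11–C1 (carbonylation of a C11 enol triflate), then C9–C10 and C14–C15 (Diels–Alder). The C13 carbonyl is only an activating group and is removed.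
- Forward: cyclopentenone → six-membered ring by cycloaddition → C13 deoxygenation, C16 oxygenation, C11 acyl group → C2–C7 chain from (S)-citronellol joined at C8 → 11-membered ring closed at C1–C2 → acetates.
- Stereochemistry: a C11 silyloxy group on the (S)-dienophile sends the diene to the opposite face (C10, C14) and later becomes the C11 carbonyl. C15 comes from the carbonyl-exo mode, C16 from Rubottom oxidation anti to O-15, C11 from convex-face hydrogenation, C5 from citronellol, C7 and C2 from CBS reductions.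

Key step: step 6

Remark: 1, 4 and 20 are taken as the commercial starting materials; locants in names are the target numbers, and "syn/anti" refer to the face of the C14 methyl group.
Remark: 9 and 10 (C13), 24 (C7) and 31 (C2) are carried as epimer mixtures because these centres are removed or reset; C9 in 8–18 is a temporary centre, drawn as formed in step 6.

**Route**

Step 1
Reactants: 1 (S)-4-(tert-butyldimethylsilyloxy)cyclopent-2-en-1-one
Product: 2 (S)-4-(tert-butyldimethylsilyloxy)-2-iodocyclopent-2-en-1-one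
Conditions: I2, pyridine, CH2Cl2, 0 °C → rt
Reagents that add atoms: iodine, II
Why: α-Iodination of the enone by conjugate addition of pyridine, iodination of the enolate and elimination; the silyloxy-bearing centre is not involved.

Step 2
Reactants: 2 (S)-4-(tert-butyldimethylsilyloxy)-2-iodocyclopent-2-en-1-one
Product: 3 (S)-4-(tert-butyldimethylsilyloxy)-2-methylcyclopent-2-en-1-one
Conditions: SnMe4, PdCl2(PhCN)2 (5 mol%), AsPh3, CuI, NMP, 60 °C
Reagents that add atoms: tetramethylstannane, C[Sn](C)(C)C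
Why: Stille coupling of the α-iodoenone under base-free conditions installs the future C14 methyl group without β-elimination of the silyloxy group.

Step 3
Reactants: 4 pent-1-yn-3-ol
Product: 5 pent-1-yn-3-one
Conditions: CrO3, H2SO4, acetone/H2O, 0 °C
Reagents that add atoms: none
Why: Jones oxidation of the secondary propargylic alcohol gives the volatile ynone, which is used as a distilled solution.

Step 4
Reactants: 5 pent-1-yn-3-one
Product: 6 (E)-1-[(4-methoxybenzyl)oxy]pent-1-en-3-one
Conditions: 4-MeOC6H4CH2OH, DABCO (10 mol%), CH2Cl2, 0 °C → rt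
Reagents that add atoms: 4-methoxybenzyl alcohol, COc1ccc(CO)cc1
Why: Amine-catalysed oxa-Michael addition of the alcohol to the ynone gives the β-alkoxy enone as the E isomer.

Step 5
Reactants: 6 (E)-1-[(4-methoxybenzyl)oxy]pent-1-en-3-one
Product: 7 (1E,3Z)-1-[(4-methoxybenzyl)oxy]-3-(triisopropylsilyloxy)penta-1,3-diene
Conditions: iPr3SiOTf, Et3N, Et2O, 0 °C
Reagents that add atoms: triisopropylsilyl trifluoromethanesulfonate, CC(C)[Si](C(C)C)(C(C)C)OS(=O)(=O)C(F)(F)F
Why: Soft enolisation of the ethyl ketone, the only enolisable position, gives the Z silyl enol ether, so the C9 methyl points outward in the diene.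

Step 6
Reactants: 3 (S)-4-(tert-butyldimethylsilyloxy)-2-methylcyclopent-2-en-1-one; 7 (1E,3Z)-1-[(4-methoxybenzyl)oxy]-3-(triisopropylsilyloxy)penta-1,3-diene
Product: 8 cis-fused cycloadduct: cyclohexene C8=C16 (8-OTIPS enol ether, 9-Me, 15-OPMB) fused at C10–C14 to a cyclopentan-13-one (11-OTBS, 14-Me); H-10, 9-Me, 15-OPMB and 11-OTBS all syn
Conditions: 7 (1.5 equiv), HNTf2 (10 mol%), CH2Cl2, −78 → −40 °C; Et3N quench
Reagents that add atoms: none
Why: Proposed new method: a [4+2] of a 2-methylcyclopent-2-enone with a 1-alkoxy-3-silyloxydiene that runs carbonyl-exo has not been shown, the closest known reaction type being the Lewis-acid- or triflimide-promoted (endo-biased or unselective) Diels–Alder addition of silyloxydienes to 2-alkylcycloalkenones, together with exo-selective cycloadditions of α-substituted enals under bulky Lewis acids. The enone, activated at oxygen by iPr3Si–NTf2 formed in situ, is attacked by the nucleophilic diene terminus C9 at the β-carbon C10 and C15 then bonds to the α-carbon C14 in a concerted but highly asynchronous (Michael-like) cycloaddition, so the regiochemistry follows the polarisation of both partners. The six-membered ring C8–C9–C10–C14–C15–C16 closes by suprafacial addition to the ring alkene, which gives the cis C10–C14 fusion and the quaternary C14 directly. The diene approaches anti to the C11 silyloxy group, the established facial bias of 4-silyloxycyclopentenones, and this fixes C10 and C14 in the absolute sense. C15 (with the temporary C9) is set by the exo mode, expected because the late-forming C14–C15 bond joins an O-silylated enol carbon and an alkoxy-bearing terminus whose bulky oxygen substituents keep apart, and because the α-methyl group removes the usual endo preference. The step thus needs anti-facial and carbonyl-exo selectivity, the first secured by the C11 OTBS group and the second by the α-methyl group and the bulky silyl groups on diene and Lewis acid.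

Step 7
Reactants: 8 cycloadduct
Product: 9 13-hydroxy analogue of 8 (C13 epimers)
Conditions: NaBH4, MeOH/CH2Cl2, −20 °C
Reagents that add atoms: none
Why: Borohydride reduction of the only ketone; the silyl enol ether and the β-silyloxy group survive these non-enolising conditions, and the C13 configuration is immaterial.

Step 8
Reactants: 9 13-hydroxy compound
Product: 10 13-O-(imidazol-1-ylcarbonothioyl) derivative of 9
Conditions: 1,1'-thiocarbonyldiimidazole, DMAP (cat.), ClCH2CH2Cl, 70 °C
Reagents that add atoms: 1,1'-thiocarbonyldiimidazole, S=C(n1ccnc1)n1ccnc1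
Why: Thiocarbonylation of the hindered alcohol under neutral conditions, which avoids an alkoxide that could trigger 1,3-silyl migration from O-11.

Step 9
Reactants: 10 thiocarbonyl imidazolide
Product: 11 13-deoxy silyl enol ether (C13 = CH2; 8-OTIPS enol ether, 15-OPMB, 11-OTBS)
Conditions: Bu3SnH, AIBN (cat.), toluene, 100 °C
Reagents that add atoms: none
Why: Barton–McCombie deoxygenation through the secondary C13 radical, which has no β-leaving group and is simply reduced.

Step 10
Reactants: 11 13-deoxy silyl enol ether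
Product: 13 8-oxo-16-(triisopropylsilyloxy) compound (O-16 anti and trans to 15-OPMB; 11-OTBS retained), via C8–C16 silyloxy epoxide 12 (not isolated)
Conditions: mCPBA, NaHCO3, CH2Cl2, −20 °C → rt
Reagents that add atoms: 3-chloroperoxybenzoic acid, OOC(=O)c1cccc(Cl)c1
Why: Rubottom oxidation: the peracid epoxidises the silyl enol ether anti to the pseudo-axial allylic 15-OPMB group, and ring opening with 1,4-silyl transfer delivers the α-silyloxy ketone with O-16 trans to O-15.

Step 11
Reactants: 13 8-oxo-16-OTIPS compound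
Product: 14 11-hydroxy-8-ketone (11-OH syn)
Conditions: HF·pyridine, pyridine, THF, 0 °C → rt
Reagents that add atoms: none
Why: Selective desilylation: the secondary TBS ether is cleaved far faster than the hindered secondary TIPS ether, and the PMB ether is inert.

Step 12
Reactants: 14 11-hydroxy-8-ketone
Product: 15 8,11-diketone
Conditions: Dess–Martin periodinane, NaHCO3, CH2Cl2, rt
Reagents that add atoms: none
Why: Buffered Dess–Martin oxidation of the secondary alcohol; C9 is still sp3, so H-10 is α to one carbonyl only.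

Step 13
Reactants: 15 8,11-diketone
Product: 16 11-(trifluoromethanesulfonyloxy)-Δ11(12) 8-ketone
Conditions: KHMDS (1.0 equiv), THF, −78 °C; PhNTf2, −78 → −40 °C
Reagents that add atoms: N-phenylbis(trifluoromethanesulfonimide), O=S(=O)(N(c1ccccc1)S(=O)(=O)C(F)(F)F)C(F)(F)F
Why: Kinetic deprotonation occurs at C12, the only methylene α to a carbonyl (the C8 ketone is flanked by two substituted methines), and the enolate is trapped on oxygen as the enol triflate.

Step 14
Reactants: 16 C11 enol triflate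
Product: 17 Δ11(12)-11-(N-methoxy-N-methylcarbamoyl) 8-ketone (amide carbon = C1)
Conditions: Pd(OAc)2 (5 mol%), dppp, CO (1 atm), MeNH(OMe)·HCl, Et3N, DMF, 50 °C
Reagents that add atoms: carbon monoxide, [C-]#[O+]; N,O-dimethylhydroxylamine hydrochloride, CNOC.Cl
Why: Palladium-catalysed aminocarbonylation of the alkenyl triflate forms the C11–C1 bond and gives the unsaturated Weinreb amide.

Step 15
Reactants: 17 unsaturated Weinreb amide
Product: 18 saturated amide with the C11–C1 bond anti (H-11 syn; 11R)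
Conditions: H2 (1 atm), 10% Pd/C, pyridine (0.5 equiv), EtOAc, rt
Reagents that add atoms: none
Why: Heterogeneous hydrogenation adds H2 syn from the convex face of the cis-hydrindane (the face of H-10 and the C14 methyl), which places C1 on the concave face as required at C11; pyridine suppresses hydrogenolysis of the PMB ether.

Step 16
Reactants: 18 saturated Weinreb amide
Product: 19 8-(trifluoromethanesulfonyloxy)-Δ8(9) amide
Conditions: KHMDS, THF, −78 °C; PhNTf2, −78 → 0 °C
Reagents that add atoms: N-phenylbis(trifluoromethanesulfonimide), O=S(=O)(N(c1ccccc1)S(=O)(=O)C(F)(F)F)C(F)(F)F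
Why: Enol triflate formation toward C9: in the chair with the C9 and C14 methyl groups equatorial, H-9 is axial and aligned with the carbonyl whereas H-16 is equatorial and shielded by the silyloxy group, and the ketone is far more acidic than the amide; the temporary C9 centre is erased.

Step 17
Reactants: 20 (S)-citronellol
Product: 22 (S)-6,6-dimethoxy-3-methylhexan-1-ol, via (S)-6-hydroxy-4-methylhexanal 21 (not isolated)
Conditions: O3, CH2Cl2/MeOH, −78 °C; Me2S, −78 °C → rt; then HC(OMe)3, PPTS (cat.), MeOH, rt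
Reagents that add atoms: trimethyl orthoformate, COC(OC)OC; methanol, CO (ozone, [O-][O+]=O, supplies only the carbonyl oxygen of 21)
Why: Ozonolysis of the trisubstituted alkene with reductive work-up gives the C2 aldehyde, which is acetalised in the same pot; the C5 stereocentre is remote and untouched.

Step 18
Reactants: 22 (S)-6,6-dimethoxy-3-methylhexan-1-ol
Product: 23 (S)-6,6-dimethoxy-3-methylhexanal
Conditions: Dess–Martin periodinane, NaHCO3, CH2Cl2, 0 °C → rt
Reagents that add atoms: none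
Why: Buffered oxidation of the primary alcohol gives the C7 aldehyde with the C2 terminus masked as the dimethyl acetal.

Step 19
Reactants: 19 C8 enol triflate; 23 (S)-6,6-dimethoxy-3-methylhexanal
Product: 24 C7 allylic alcohol (C8–C7 bond formed; 7-OH epimers; chain C7–C2 with 5S-Me and C2 dimethyl acetal)
Conditions: CrCl2 (6 equiv), NiCl2 (2 mol%), DMF, rt
Reagents that add atoms: none
Why: Nozaki–Hiyama–Kishi coupling: Ni(0) inserts into the alkenyl triflate and the derived alkenylchromium(III) species adds only to the aldehyde (Weinreb amide and acetal are inert); C7 is reset in steps 20–21.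

Step 20
Reactants: 24 C7 allylic alcohol
Product: 25 C7 enone (C7=O conjugated to C8=C9)
Conditions: Dess–Martin periodinane, NaHCO3, CH2Cl2, rt
Reagents that add atoms: none
Why: Oxidation of the allylic alcohol converts both C7 epimers into one enone.

Step 21
Reactants: 25 C7 enone
Product: 26 (7S)-allylic alcohol
Conditions: (R)-2-methyl-CBS-oxazaborolidine (0.3 equiv), catecholborane, toluene, −78 °C
Reagents that add atoms: none
Why: CBS reduction: with the tetrasubstituted cycloalkenyl group as the large and the C6 methylene as the small substituent, the (R)-catalyst gives the 7S carbinol, and catecholborane at low temperature leaves the amide untouched.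

Step 22
Reactants: 26 (7S)-allylic alcohol
Product: 27 (7S)-7-(tert-butyldimethylsilyloxy) compound
Conditions: TBSCl, imidazole, DMAP (cat.), DMF, 40 °C
Reagents that add atoms: tert-butyldimethylsilyl chloride, CC(C)(C)[Si](C)(C)Cl
Why: Silylation under conditions that do not activate the dimethyl acetal (a silyl triflate would).

Step 23
Reactants: 27 7-OTBS Weinreb amide
Product: 28 C1 methyl ketone (11-acetyl)
Conditions: MeMgBr, THF, 0 °C; aq. NH4Cl
Reagents that add atoms: methylmagnesium bromide, C[Mg]Br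
Why: Weinreb ketone synthesis: the chelated tetrahedral intermediate prevents over-addition, and no other electrophile is present.

Step 24
Reactants: 28 C1 methyl ketone
Product: 29 C1 enol triflate (11-[1-(trifluoromethanesulfonyloxy)vinyl])
Conditions: KHMDS, THF, −78 °C; N-(5-chloropyridin-2-yl)bis(trifluoromethanesulfonimide), −78 °C
Reagents that add atoms: N-(5-chloropyridin-2-yl)bis(trifluoromethanesulfonimide), O=S(=O)(N(c1ccc(Cl)cn1)S(=O)(=O)C(F)(F)F)C(F)(F)F
Why: Kinetic deprotonation of the methyl group rather than the hindered C11 methine, with fast O-triflation at −78 °C, gives the 1,1-disubstituted alkenyl triflate without epimerising C11.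

Step 25
Reactants: 29 C1 enol triflate
Product: 30 C2 aldehyde
Conditions: PPTS (cat.), acetone/H2O (10:1), rt
Reagents that add atoms: water, O
Why: Mild acetal hydrolysis releases the aldehyde while the silyl ethers, PMB ether and alkenyl triflate are stable.

Step 26
Reactants: 30 C2 aldehyde
Product: 31 macrocyclic allylic alcohol (11-membered ring C1–C11; 1-methylene; 2-OH epimers; 7-OTBS, 16-OTIPS, 15-OPMB)
Conditions: CrCl2 (10 equiv), NiCl2 (2 mol%), DMF/THF, rt, slow addition to 2 mM
Reagents that add atoms: none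
Why: Intramolecular Nozaki–Hiyama–Kishi reaction of the alkenyl triflate onto the C2 aldehyde under high dilution closes the 11-membered ring at C1–C2 and creates the exocyclic methylene in the same operation; C2 is reset in steps 27–28.

Step 27
Reactants: 31 macrocyclic allylic alcohol
Product: 32 macrocyclic 1-methylene-2-ketone
Conditions: Dess–Martin periodinane, NaHCO3, CH2Cl2, 0 °C
Reagents that add atoms: none
Why: Buffered oxidation converts both C2 epimers into one cross-conjugated enone, which is used without delay.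

Step 28
Reactants: 32 macrocyclic 1-methylene-2-ketone
Product: 33 (2R)-allylic alcohol
Conditions: (S)-2-methyl-CBS-oxazaborolidine (0.5 equiv), catecholborane, toluene, −78 °C
Reagents that add atoms: none
Why: CBS reduction with the branched alkenyl carbon C1 as the large and the C3 methylene as the small substituent gives the 2R alcohol by 1,2-reduction under the (S)-catalyst.

Step 29
Reactants: 33 (2R)-allylic alcohol
Product: 34 2,7,16-triol 15-PMB ether
Conditions: TBAF, THF, rt → 45 °C
Reagents that add atoms: none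
Why: Fluoride removes the TBS and TIPS ethers while the PMB ether on O-15 stays.

Step 30
Reactants: 34 2,7,16-triol 15-PMB ether
Product: 35 2,7,16-triacetate 15-PMB ether
Conditions: Ac2O, pyridine, DMAP (cat.), CH2Cl2, rt
Reagents that add atoms: acetic anhydride, CC(=O)OC(C)=O
Why: DMAP-catalysed acetylation of the three free secondary alcohols, with O-15 still protected.

Step 31
Reactants: 35 2,7,16-triacetate 15-PMB ether
Product: 36 CNP0318778.1 (target)
Conditions: DDQ, CH2Cl2/pH 7 buffer (10:1), 0 °C → rt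
Reagents that add atoms: none
Why: Oxidative PMB cleavage under neutral conditions frees the C15 hydroxyl without acyl migration from O-16 and without touching the alkenes or allylic acetates.

**Compound list**

1 | (S)-4-(tert-butyldimethylsilyloxy)cyclopent-2-en-1-one | O=C1C=C[C@@H](O[Si](C)(C)C(C)(C)C)C1 | starting material
2 | (S)-4-(tert-butyldimethylsilyloxy)-2-iodocyclopent-2-en-1-one | O=C1C(I)=C[C@@H](O[Si](C)(C)C(C)(C)C)C1 | intermediate
3 | (S)-4-(tert-butyldimethylsilyloxy)-2-methylcyclopent-2-en-1-one | CC1=C[C@@H](O[Si](C)(C)C(C)(C)C)CC1=O | intermediate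
4 | pent-1-yn-3-ol (racemic) | CCC(O)C#C | starting material
5 | pent-1-yn-3-one | CCC(=O)C#C | intermediate
6 | (E)-1-[(4-methoxybenzyl)oxy]pent-1-en-3-one | CCC(=O)/C=C/OCc1ccc(OC)cc1 | intermediate
7 | (1E,3Z)-1-[(4-methoxybenzyl)oxy]-3-(triisopropylsilyloxy)penta-1,3-diene | C/C=C(O[Si](C(C)C)(C(C)C)C(C)C)/C=C/OCc1ccc(OC)cc1 | intermediate
8 | cycloadduct: cis-hydrindan-13-one, 8-OTIPS enol ether (C8=C16), 9-Me, 15-OPMB, 11-OTBS, all syn with H-10 | C[C@@H]1C(O[Si](C(C)C)(C(C)C)C(C)C)=C[C@H](OCc3ccc(OC)cc3)[C@@]2(C)C(=O)C[C@H](O[Si](C)(C)C(C)(C)C)[C@@H]12 | intermediate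
9 | 13-hydroxy analogue of 8 (C13 epimers) | C[C@@H]1C(O[Si](C(C)C)(C(C)C)C(C)C)=C[C@H](OCc3ccc(OC)cc3)[C@@]2(C)C(O)C[C@H](O[Si](C)(C)C(C)(C)C)[C@@H]12 | intermediate
10 | 13-O-(imidazol-1-ylcarbonothioyl) derivative of 9 | C[C@@H]1C(O[Si](C(C)C)(C(C)C)C(C)C)=C[C@H](OCc3ccc(OC)cc3)[C@@]2(C)C(OC(=S)n4ccnc4)C[C@H](O[Si](C)(C)C(C)(C)C)[C@@H]12 | intermediate
11 | 13-deoxy silyl enol ether | C[C@@H]1C(O[Si](C(C)C)(C(C)C)C(C)C)=C[C@H](OCc3ccc(OC)cc3)[C@@]2(C)CC[C@H](O[Si](C)(C)C(C)(C)C)[C@@H]12 | intermediate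
12 | C8–C16 silyloxy epoxide of 11 (epoxide oxygen anti) | C[C@@H]1[C@@]3(O[Si](C(C)C)(C(C)C)C(C)C)O[C@H]3[C@H](OCc4ccc(OC)cc4)[C@@]2(C)CC[C@H](O[Si](C)(C)C(C)(C)C)[C@@H]12 | intermediate (not isolated)
13 | 8-oxo-16-OTIPS compound (O-16 anti, trans to 15-OPMB) | C[C@@H]1C(=O)[C@@H](O[Si](C(C)C)(C(C)C)C(C)C)[C@H](OCc3ccc(OC)cc3)[C@@]2(C)CC[C@H](O[Si](C)(C)C(C)(C)C)[C@@H]12 | intermediate
14 | 11-hydroxy-8-ketone | C[C@@H]1C(=O)[C@@H](O[Si](C(C)C)(C(C)C)C(C)C)[C@H](OCc3ccc(OC)cc3)[C@@]2(C)CC[C@H](O)[C@@H]12 | intermediate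
15 | 8,11-diketone | C[C@@H]1C(=O)[C@@H](O[Si](C(C)C)(C(C)C)C(C)C)[C@H](OCc3ccc(OC)cc3)[C@@]2(C)CCC(=O)[C@@H]12 | intermediate
16 | C11 enol triflate (C11=C12) 8-ketone | C[C@@H]1C(=O)[C@@H](O[Si](C(C)C)(C(C)C)C(C)C)[C@H](OCc3ccc(OC)cc3)[C@@]2(C)CC=C(OS(=O)(=O)C(F)(F)F)[C@@H]12 | intermediate
17 | Δ11(12) Weinreb amide 8-ketone | C[C@@H]1C(=O)[C@@H](O[Si](C(C)C)(C(C)C)C(C)C)[C@H](OCc3ccc(OC)cc3)[C@@]2(C)CC=C(C(=O)N(C)OC)[C@@H]12 | intermediate
18 | saturated Weinreb amide 8-ketone (C11–C1 anti, 11R) | C[C@@H]1C(=O)[C@@H](O[Si](C(C)C)(C(C)C)C(C)C)[C@H](OCc3ccc(OC)cc3)[C@@]2(C)CC[C@@H](C(=O)N(C)OC)[C@@H]12 | intermediate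
19 | C8 enol triflate (C8=C9) Weinreb amide | CC1=C(OS(=O)(=O)C(F)(F)F)[C@@H](O[Si](C(C)C)(C(C)C)C(C)C)[C@H](OCc3ccc(OC)cc3)[C@@]2(C)CC[C@@H](C(=O)N(C)OC)[C@@H]12 | intermediate
20 | (S)-citronellol | OCC[C@@H](C)CCC=C(C)C | starting material
21 | (S)-6-hydroxy-4-methylhexanal | OCC[C@@H](C)CCC=O | intermediate (not isolated)
22 | (S)-6,6-dimethoxy-3-methylhexan-1-ol | OCC[C@@H](C)CCC(OC)OC | intermediate
23 | (S)-6,6-dimethoxy-3-methylhexanal | O=CC[C@@H](C)CCC(OC)OC | intermediate
24 | C7 allylic alcohol (C7 epimers), C2 dimethyl acetal | CC1=C(C(O)C[C@@H](C)CCC(OC)OC)[C@@H](O[Si](C(C)C)(C(C)C)C(C)C)[C@H](OCc3ccc(OC)cc3)[C@@]2(C)CC[C@@H](C(=O)N(C)OC)[C@@H]12 | intermediate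
25 | C7 enone | CC1=C(C(=O)C[C@@H](C)CCC(OC)OC)[C@@H](O[Si](C(C)C)(C(C)C)C(C)C)[C@H](OCc3ccc(OC)cc3)[C@@]2(C)CC[C@@H](C(=O)N(C)OC)[C@@H]12 | intermediate
26 | (7S)-allylic alcohol | CC1=C([C@@H](O)C[C@@H](C)CCC(OC)OC)[C@@H](O[Si](C(C)C)(C(C)C)C(C)C)[C@H](OCc3ccc(OC)cc3)[C@@]2(C)CC[C@@H](C(=O)N(C)OC)[C@@H]12 | intermediate
27 | (7S)-7-OTBS Weinreb amide | CC1=C([C@@H](O[Si](C)(C)C(C)(C)C)C[C@@H](C)CCC(OC)OC)[C@@H](O[Si](C(C)C)(C(C)C)C(C)C)[C@H](OCc3ccc(OC)cc3)[C@@]2(C)CC[C@@H](C(=O)N(C)OC)[C@@H]12 | intermediate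
28 | C1 methyl ketone (11-acetyl) | CC1=C([C@@H](O[Si](C)(C)C(C)(C)C)C[C@@H](C)CCC(OC)OC)[C@@H](O[Si](C(C)C)(C(C)C)C(C)C)[C@H](OCc3ccc(OC)cc3)[C@@]2(C)CC[C@@H](C(C)=O)[C@@H]12 | intermediate
29 | C1 enol triflate, C2 dimethyl acetal | CC1=C([C@@H](O[Si](C)(C)C(C)(C)C)C[C@@H](C)CCC(OC)OC)[C@@H](O[Si](C(C)C)(C(C)C)C(C)C)[C@H](OCc3ccc(OC)cc3)[C@@]2(C)CC[C@@H](C(=C)OS(=O)(=O)C(F)(F)F)[C@@H]12 | intermediate
30 | C1 enol triflate, C2 aldehyde | CC1=C([C@@H](O[Si](C)(C)C(C)(C)C)C[C@@H](C)CCC=O)[C@@H](O[Si](C(C)C)(C(C)C)C(C)C)[C@H](OCc3ccc(OC)cc3)[C@@]2(C)CC[C@@H](C(=C)OS(=O)(=O)C(F)(F)F)[C@@H]12 | intermediate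
31 | macrocyclic allylic alcohol (C2 epimers) | C=C1C(O)CC[C@H](C)C[C@H](O[Si](C)(C)C(C)(C)C)C2=C(C)[C@@H]3[C@H]1CC[C@]3(C)[C@@H](OCc4ccc(OC)cc4)[C@@H]2O[Si](C(C)C)(C(C)C)C(C)C | intermediate
32 | macrocyclic 1-methylene-2-ketone | C=C1C(=O)CC[C@H](C)C[C@H](O[Si](C)(C)C(C)(C)C)C2=C(C)[C@@H]3[C@H]1CC[C@]3(C)[C@@H](OCc4ccc(OC)cc4)[C@@H]2O[Si](C(C)C)(C(C)C)C(C)C | intermediate
33 | (2R)-macrocyclic allylic alcohol | C=C1[C@H](O)CC[C@H](C)C[C@H](O[Si](C)(C)C(C)(C)C)C2=C(C)[C@@H]3[C@H]1CC[C@]3(C)[C@@H](OCc4ccc(OC)cc4)[C@@H]2O[Si](C(C)C)(C(C)C)C(C)C | intermediate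
34 | 2,7,16-triol 15-PMB ether | C=C1[C@H](O)CC[C@H](C)C[C@H](O)C2=C(C)[C@@H]3[C@H]1CC[C@]3(C)[C@@H](OCc4ccc(OC)cc4)[C@@H]2O | intermediate
35 | 2,7,16-triacetate 15-PMB ether | C=C1[C@H](OC(C)=O)CC[C@H](C)C[C@H](OC(C)=O)C2=C(C)[C@@H]3[C@H]1CC[C@]3(C)[C@@H](OCc4ccc(OC)cc4)[C@@H]2OC(C)=O | intermediate
36 | CNP0318778.1 (2R,5S,7S,10S,11R,14S,15R,16R in the numbering used here) | C=C1[C@H](OC(C)=O)CC[C@H](C)C[C@H](OC(C)=O)C2=C(C)[C@@H]3[C@H]1CC[C@]3(C)[C@@H](O)[C@@H]2OC(C)=O | target

**Totals**

Total step count: 31. Longest linear sequence: 27 steps (steps 3–16 and 19–31, from pent-1-yn-3-ol).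

**Steps most likely to fail**

1. Step 6 (Proposed new method). The cycloaddition may run with the ring carbonyl endo, or with little exo preference, which inverts C15 (and the temporary C9) relative to the ring fusion; the facial control by the C11 silyloxy group is not the concern. The fallback sets out from 3 and 7, uses known chemistry and returns at 11.
   - Ordinary Me2AlCl promotion (CH2Cl2, −78 °C) should give mainly the carbonyl-endo adduct, the C9,C15-bis-epimer of 8 F1.
   - The operations of steps 7–9 give in turn the C13 alcohol F2, its imidazolylthiocarbonyl derivative F3 and the deoxygenated silyl enol ether F4.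
   - F4 is unravelled in the classical way for 1-alkoxy-3-silyloxydiene adducts (TFA, CH2Cl2, 0 °C), which erases C15; DBU then equilibrates the epimerisable C9 methyl to the equatorial position, giving the C8 enone with a C15=C16 double bond F5.
   - Copper-catalysed conjugate borylation (B2pin2, CuCl, NaOtBu, DPEphos, MeOH, THF) should add boron axially at C15, trans to the axial C13 methylene and therefore syn to the C14 methyl. This gives the β-boryl ketone F6, which is oxidised without isolation (NaBO3) to the 15-hydroxy-8-ketone F7.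
   - 4-Methoxybenzyl trichloroacetimidate with La(OTf)3 gives the 15-PMB ether ketone F8.
   - Kinetic enolisation toward the C16 methylene (LDA, THF, −78 °C; iPr3SiOTf) returns to 11.

2. Step 26. Intermolecular coupling and protonolysis of the alkenylchromium species may outrun closure of the strained 11-membered ring. The fallback sets out from 29 and returns at 31.
   - LDA (THF, −78 °C) eliminates triflate to give the C11-ethynyl acetal F9.
   - Acetal hydrolysis as in step 25 gives the ynal F10.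
   - Nickel-catalysed reductive alkyne–aldehyde macrocyclisation (Ni(cod)2, a bulky N-heterocyclic carbene ligand, Et3SiH, toluene, high dilution) forms the C1–C2 bond at the internal alkyne carbon. This known ligand-controlled regiochemistry gives the macrocyclic 2-triethylsilyl ether with the exocyclic methylene F11 (C2 epimers).
   - PPTS in MeOH removes the triethylsilyl group selectively and returns to 31.

3. Step 28. Reagent control over the macrocyclic exocyclic enone may be weak, and 1,4-reduction may compete. The fallback sets out from 31 and returns at 33, so that steps 27 and 28 are not needed.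
   - The C2 epimers of 31 are separated; the 2R epimer is 33.
   - The 2S alcohol F12 is inverted by Mitsunobu esterification (4-nitrobenzoic acid, PPh3, DIAD, toluene, 0 °C) to the 2R 4-nitrobenzoate F13.
   - Methanolysis (K2CO3, MeOH) returns to 33.

**Further compounds**

F1 | step 6 | C9,C15-bis-epimer of 8 (carbonyl-endo adduct) | C[C@H]1C(O[Si](C(C)C)(C(C)C)C(C)C)=C[C@@H](OCc3ccc(OC)cc3)[C@@]2(C)C(=O)C[C@H](O[Si](C)(C)C(C)(C)C)[C@@H]12
F2 | step 6 | C13 alcohol of F1 (C13 epimers) | C[C@H]1C(O[Si](C(C)C)(C(C)C)C(C)C)=C[C@@H](OCc3ccc(OC)cc3)[C@@]2(C)C(O)C[C@H](O[Si](C)(C)C(C)(C)C)[C@@H]12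
F3 | step 6 | 13-O-(imidazol-1-ylcarbonothioyl) derivative of F2 | C[C@H]1C(O[Si](C(C)C)(C(C)C)C(C)C)=C[C@@H](OCc3ccc(OC)cc3)[C@@]2(C)C(OC(=S)n4ccnc4)C[C@H](O[Si](C)(C)C(C)(C)C)[C@@H]12
F4 | step 6 | C9,C15-bis-epimer of 11 | C[C@H]1C(O[Si](C(C)C)(C(C)C)C(C)C)=C[C@@H](OCc3ccc(OC)cc3)[C@@]2(C)CC[C@H](O[Si](C)(C)C(C)(C)C)[C@@H]12
F5 | step 6 | C8 enone with C15=C16 (11-OTBS, 9-Me equatorial) | C[C@@H]1C(=O)C=C[C@@]2(C)CC[C@H](O[Si](C)(C)C(C)(C)C)[C@@H]12
F6 | step 6 | 15-(pinacolatoboryl)-8-ketone (boron syn; not isolated) | C[C@@H]1C(=O)C[C@H](B3OC(C)(C)C(C)(C)O3)[C@@]2(C)CC[C@H](O[Si](C)(C)C(C)(C)C)[C@@H]12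
F7 | step 6 | 15-hydroxy-8-ketone (15-OH syn) | C[C@@H]1C(=O)C[C@H](O)[C@@]2(C)CC[C@H](O[Si](C)(C)C(C)(C)C)[C@@H]12
F8 | step 6 | 15-PMB ether 8-ketone | C[C@@H]1C(=O)C[C@H](OCc3ccc(OC)cc3)[C@@]2(C)CC[C@H](O[Si](C)(C)C(C)(C)C)[C@@H]12
F9 | step 26 | C11-ethynyl compound, C2 dimethyl acetal | CC1=C([C@@H](O[Si](C)(C)C(C)(C)C)C[C@@H](C)CCC(OC)OC)[C@@H](O[Si](C(C)C)(C(C)C)C(C)C)[C@H](OCc3ccc(OC)cc3)[C@@]2(C)CC[C@@H](C#C)[C@@H]12
F10 | step 26 | C11-ethynyl C2 aldehyde (ynal) | CC1=C([C@@H](O[Si](C)(C)C(C)(C)C)C[C@@H](C)CCC=O)[C@@H](O[Si](C(C)C)(C(C)C)C(C)C)[C@H](OCc3ccc(OC)cc3)[C@@]2(C)CC[C@@H](C#C)[C@@H]12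
F11 | step 26 | macrocyclic 2-triethylsilyl ether with exocyclic methylene (C2 epimers) | C=C1C(O[Si](CC)(CC)CC)CC[C@H](C)C[C@H](O[Si](C)(C)C(C)(C)C)C2=C(C)[C@@H]3[C@H]1CC[C@]3(C)[C@@H](OCc4ccc(OC)cc4)[C@@H]2O[Si](C(C)C)(C(C)C)C(C)C
F12 | step 28 | (2S)-epimer of 33 | C=C1[C@@H](O)CC[C@H](C)C[C@H](O[Si](C)(C)C(C)(C)C)C2=C(C)[C@@H]3[C@H]1CC[C@]3(C)[C@@H](OCc4ccc(OC)cc4)[C@@H]2O[Si](C(C)C)(C(C)C)C(C)C
F13 | step 28 | (2R)-4-nitrobenzoate of 33 | C=C1[C@H](OC(=O)c5ccc(cc5)[N+](=O)[O-])CC[C@H](C)C[C@H](O[Si](C)(C)C(C)(C)C)C2=C(C)[C@@H]3[C@H]1CC[C@]3(C)[C@@H](OCc4ccc(OC)cc4)[C@@H]2O[Si](C(C)C)(C(C)C)C(C)C
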